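**Retrosynthetic overview**
1. The target (C3‑aryl/C4‑aroyl trans, C4‑aroyl/C5‑aryl cis) is the C4 epimer of a normal endo chalcone–diene adduct; C4 is erased as a silyl enol ether and re‑set last by proton delivery from the neighbouring phenol.
2. That endo heptaphenol comes from a hexa‑O‑allyl cyclohexene made by a chiral‑borate‑catalysed (metal‑free) asymmetric Diels–Alder reaction of a dienyl chalcone with the diallyl ether of isobavachalcone; this fixes C3 and C5.
3. The dienyl chalcone comes from a Claisen–Schmidt condensation; its dienyl acetophenone half comes from Suzuki coupling of 3‑iodo‑2,4‑dihydroxyacetophenone.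
4. Rings: all four benzene rings are bought; the cyclohexene is the only ring formed, in the Diels–Alder step.

**Assumptions**
- Ring numbering used throughout: C1 = C–CH3, C2 = olefinic CH, C3 = CH–(chalcone aryl), C4 = CH–aroyl, C5 = CH–(4‑hydroxyphenyl), C6 = CH2; the target SMILES reads 3S,4S,5S.
- Compounds 3 and 9 are bought (3 is otherwise one hydroboration from 2‑methylbut‑1‑en‑3‑yne and pinacolborane).
- The VANOL enantiomer that gives 11 is meant in step 7; the sense of induction is to be confirmed on 11 by crystallography.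

**Route**

Step 1
Reactants: 1 2,4‑dihydroxyacetophenone
Product: 2 3‑iodo‑2,4‑dihydroxyacetophenone
Conditions: I2 (0.4 equiv), HIO3 (0.2 equiv), EtOH/H2O, 35 °C
Reagents that add atoms: iodine, [I][I]; iodic acid, OI(=O)=O
Why: Electrophilic aromatic iodination with in situ generated iodonium goes to C3, the position activated by both hydroxyl groups, and the ortho‑coupled H5/H6 doublets confirm the regiochemistry.

Step 2
Reactants: 2 3‑iodo‑2,4‑dihydroxyacetophenone; 3 (E)‑3‑methylbuta‑1,3‑dienyl pinacol boronate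
Product: 4 3‑[(E)‑3‑methylbuta‑1,3‑dienyl]‑2,4‑dihydroxyacetophenone
Conditions: Pd(dppf)Cl2 (5 mol %), K2CO3, 1,4‑dioxane/H2O, 70 °C; pH 7 work‑up, Et3N‑deactivated silica
Reagents that add atoms: none
Why: Suzuki–Miyaura coupling of an aryl iodide with an E‑alkenyl boronate proceeds with retention of alkene geometry and tolerates free phenols under aqueous carbonate.

Step 3
Reactants: 4 3‑[(E)‑3‑methylbuta‑1,3‑dienyl]‑2,4‑dihydroxyacetophenone
Product: 5 2,4‑bis(allyloxy)‑3‑[(E)‑3‑methylbuta‑1,3‑dienyl]acetophenone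
Conditions: allyl bromide (3 equiv), K2CO3, DMF, 60 °C
Reagents that add atoms: allyl bromide, C=CCBr
Why: Williamson etherification caps both phenols with a base‑stable group removable later by palladium, so the ortho‑hydroxy diene can no longer cyclise to a chromene.

Step 4
Reactants: 6 2,4‑dihydroxybenzaldehyde
Product: 7 2,4‑bis(allyloxy)benzaldehyde
Conditions: allyl bromide (2.6 equiv), K2CO3, DMF, 60 °C
Reagents that add atoms: allyl bromide, C=CCBr
Why: Williamson etherification of both phenols gives an aldehyde that stays electrophilic under the basic aldol conditions.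

Step 5
Reactants: 5 2,4‑bis(allyloxy)‑3‑[(E)‑3‑methylbuta‑1,3‑dienyl]acetophenone; 7 2,4‑bis(allyloxy)benzaldehyde
Product: 8 tetra‑O‑allyl dienyl chalcone
Conditions: KOH (aq. 50 %), EtOH, 0 to 23 °C
Reagents that add atoms: none
Why: Claisen–Schmidt aldol condensation of a methyl ketone with a non‑enolisable aldehyde gives the E‑enone under thermodynamic control, and diene and allyl ethers are inert to hydroxide at room temperature.

Step 6
Reactants: 9 isobavachalcone
Product: 10 4,4'‑di‑O‑allyl isobavachalcone (2'‑OH free)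
Conditions: allyl bromide (2.2 equiv), K2CO3, acetone, 23 to 40 °C
Reagents that add atoms: allyl bromide, C=CCBr
Why: Chemoselective Williamson etherification, because the 2'‑hydroxyl is hydrogen‑bonded to the carbonyl and flanked by the prenyl group and so stays free for later boron chelation.

Step 7
Reactants: 8 tetra‑O‑allyl dienyl chalcone; 10 4,4'‑di‑O‑allyl isobavachalcone
Product: 11 (3S,4R,5S) hexa‑O‑allyl endo cyclohexene adduct
Conditions: 8 (1.5 equiv), VANOL (20 mol %, antipode giving the 3S,4R,5S adduct), B(OPh)3 (20 mol %), 4 Å MS, PhCF3, 40 °C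
Reagents that add atoms: none
Why: Chiral borate Lewis acid catalysed Diels–Alder reaction in which only the 2'‑hydroxy ketone of 10 chelates boron, the ligand shields one enone face and the endo transition state sets C3 (S), C4 (R) and C5 (S) together (C3/C4 cis, C4/C5 trans).

Step 8
Reactants: 11 (3S,4R,5S) hexa‑O‑allyl endo cyclohexene adduct
Product: 12 (3S,4R,5S) endo heptaphenol
Conditions: Pd(PPh3)4 (10 mol %), K2CO3, MeOH/THF, 40 °C, argon; pH 5 phosphate buffer work‑up
Reagents that add atoms: none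
Why: Tsuji–Trost type deallylation, in which the π‑allyl palladium species formed from each aryl allyl ether is captured by methanol, frees all phenols without acid, leaving the prenyl group and the acid‑sensitive aryl‑cyclohexene untouched.

Step 9
Reactants: 12 (3S,4R,5S) endo heptaphenol
Product: 14 target (3S,4S,5S) heptaphenol, via octakis(trimethylsilyl) silyl enol ether 13 (not isolated)
Conditions: Me3SiOTf (12 equiv), Et3N (16 equiv), CH2Cl2, 0 to 23 °C; evaporate, take up in pentane, filter; then THF/MeOH 9:1 (0.002 mol/L), −20 to 20 °C; aq. citric acid work‑up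
Reagents that add atoms: none
Why: Proposed new method: phenol‑relayed ketonisation — soft enolisation erases C4 as silyl enol ether 13, neutral methanolysis then frees the aryl silyl ethers first (fastest the one para to the chalcone carbonyl on the C3 aryl), and that acidic phenol, held on the face of the enol ether that carries the C3 aryl, protonates C4 through a six‑membered O–H···C transition state faster than any external acid at high dilution, so hydrogen enters syn to the C3 aryl and the aroyl group ends trans to it and cis to the C5 aryl (4S); the closest known reaction types are kinetic ketonisation of exocyclic enols with intramolecular proton delivery and general‑acid hydrolysis of silyl enol ethers.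

**Compound list**
1 | 1‑(2,4‑dihydroxyphenyl)ethanone | CC(=O)c1ccc(O)cc1O | starting material
2 | 1‑(2,4‑dihydroxy‑3‑iodophenyl)ethanone | CC(=O)c1ccc(O)c(I)c1O | intermediate
3 | 4,4,5,5‑tetramethyl‑2‑[(1E)‑3‑methylbuta‑1,3‑dien‑1‑yl]‑1,3,2‑dioxaborolane | CC(=C)/C=C/B1OC(C)(C)C(C)(C)O1 | starting material
4 | 1‑{2,4‑dihydroxy‑3‑[(1E)‑3‑methylbuta‑1,3‑dien‑1‑yl]phenyl}ethanone | CC(=O)c1ccc(O)c(/C=C/C(C)=C)c1O | intermediate
5 | 1‑{3‑[(1E)‑3‑methylbuta‑1,3‑dien‑1‑yl]‑2,4‑bis(prop‑2‑en‑1‑yloxy)phenyl}ethanone | CC(=O)c1ccc(OCC=C)c(/C=C/C(C)=C)c1OCC=C | intermediate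
6 | 2,4‑dihydroxybenzaldehyde | O=Cc1ccc(O)cc1O | starting material
7 | 2,4‑bis(prop‑2‑en‑1‑yloxy)benzaldehyde | O=Cc1ccc(OCC=C)cc1OCC=C | intermediate
8 | (2E)‑1‑{3‑[(1E)‑3‑methylbuta‑1,3‑dien‑1‑yl]‑2,4‑bis(prop‑2‑en‑1‑yloxy)phenyl}‑3‑[2,4‑bis(prop‑2‑en‑1‑yloxy)phenyl]prop‑2‑en‑1‑one | C=CCOc1ccc(/C=C/C(=O)c2ccc(OCC=C)c(/C=C/C(C)=C)c2OCC=C)c(OCC=C)c1 | intermediate
9 | isobavachalcone, (2E)‑1‑[2,4‑dihydroxy‑3‑(3‑methylbut‑2‑en‑1‑yl)phenyl]‑3‑(4‑hydroxyphenyl)prop‑2‑en‑1‑one | CC(C)=CCc1c(O)ccc(C(=O)/C=C/c2ccc(O)cc2)c1O | starting material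
10 | (2E)‑1‑[2‑hydroxy‑3‑(3‑methylbut‑2‑en‑1‑yl)‑4‑(prop‑2‑en‑1‑yloxy)phenyl]‑3‑[4‑(prop‑2‑en‑1‑yloxy)phenyl]prop‑2‑en‑1‑one | CC(C)=CCc1c(OCC=C)ccc(C(=O)/C=C/c2ccc(OCC=C)cc2)c1O | intermediate
11 | (3S,4R,5S)‑1‑methylcyclohex‑1‑ene with, at C3, 2,6‑bis(allyloxy)‑3‑[(2E)‑3‑(2,4‑bis(allyloxy)phenyl)prop‑2‑enoyl]phenyl; at C4, 4‑(allyloxy)‑2‑hydroxy‑3‑(3‑methylbut‑2‑enyl)benzoyl; at C5, 4‑(allyloxy)phenyl (C3/C4 cis, C4/C5 trans) | CC(C)=CCc1c(OCC=C)ccc(C(=O)[C@H]2[C@@H](c3c(OCC=C)ccc(C(=O)/C=C/c4ccc(OCC=C)cc4OCC=C)c3OCC=C)C=C(C)C[C@@H]2c2ccc(OCC=C)cc2)c1O | intermediate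
12 | (3S,4R,5S)‑1‑methylcyclohex‑1‑ene with, at C3, 2,6‑dihydroxy‑3‑[(2E)‑3‑(2,4‑dihydroxyphenyl)prop‑2‑enoyl]phenyl; at C4, 2,4‑dihydroxy‑3‑(3‑methylbut‑2‑enyl)benzoyl; at C5, 4‑hydroxyphenyl (C4 epimer of the target) | CC(C)=CCc1c(O)ccc(C(=O)[C@H]2[C@@H](c3c(O)ccc(C(=O)/C=C/c4ccc(O)cc4O)c3O)C=C(C)C[C@@H]2c2ccc(O)cc2)c1O | intermediate
13 | octakis(trimethylsilyl) derivative of 12: all seven phenols as Me3Si ethers and the C4 ketone as its exocyclic trimethylsilyl enol ether (C4 sp2, enol geometry not defined; C3 and C5 arranged as in 12, descriptors 3S,5R by priority change only) | CC(C)=CCc1c(O[Si](C)(C)C)ccc(C(O[Si](C)(C)C)=C2[C@@H](c3c(O[Si](C)(C)C)ccc(C(=O)/C=C/c4ccc(O[Si](C)(C)C)cc4O[Si](C)(C)C)c3O[Si](C)(C)C)C=C(C)C[C@@H]2c2ccc(O[Si](C)(C)C)cc2)c1O[Si](C)(C)C | intermediate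
14 | CNP0218862.3: (3S,4S,5S)‑1‑methylcyclohex‑1‑ene with, at C3, 2,6‑dihydroxy‑3‑[(2E)‑3‑(2,4‑dihydroxyphenyl)prop‑2‑enoyl]phenyl; at C4, 2,4‑dihydroxy‑3‑(3‑methylbut‑2‑enyl)benzoyl; at C5, 4‑hydroxyphenyl (C3/C4 trans, C4/C5 cis) | CC(C)=CCc1c(O)ccc(C(=O)[C@@H]2[C@@H](c3c(O)ccc(C(=O)/C=C/c4ccc(O)cc4O)c3O)C=C(C)C[C@@H]2c2ccc(O)cc2)c1O | target

**Step count and risks**
Total steps: 9. Longest linear sequence: 7 (steps 1, 2, 3, 5, 7, 8, 9).

Steps most likely to fail:

Step 9 (the new step). Soft enolisation of the hindered C4–H may be slow, and an external acid may protonate 13 from the open face and return 12 (which is recovered and recycled). Fallback by known chemistry, setting out from 11 and returning at 14: the last phenol of 11 is capped (allyl bromide, Cs2CO3, DMF, 50 °C) to give the hepta‑O‑allyl endo ketone F1. C4 is then equilibrated by ordinary base‑mediated α‑epimerisation (KOtBu 0.3 equiv, tBuOH/THF, 23 °C). The (3S,4S,5S) hepta‑O‑allyl epimer F2 is separated by preparative HPLC while F1 is recycled, and F2 is deallylated under the step 8 conditions to give 14.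

Step 7. Risks are incomplete endo/exo and facial selectivity, slow turnover through product binding to boron, and acid sensitivity of the electron‑rich diene. Fallback setting out from 8 and 10 and returning at 11: the cycloaddition is run without a chiral catalyst on silica‑supported silver nanoparticles (zerovalent silver on SiO2, CH2Cl2, 50 °C). The racemic endo adduct is isolated and resolved by preparative HPLC on a chiral stationary phase; the unwanted mirror‑image endo adduct F3 is set aside.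

Step 2. The coupling is run on an unprotected, doubly ortho‑substituted iodoresorcinol, and the product 4 is an acid‑sensitive ortho‑hydroxy diene. Fallback setting out from 2 and returning at 5: Heck coupling of 2 with 2‑methylbut‑3‑en‑2‑ol (Pd(OAc)2, K2CO3, Bu4NCl, DMF, 80 °C) gives the tertiary allylic alcohol F4. Double O‑allylation (allyl bromide, K2CO3, DMF, 60 °C) gives the bis(allyl ether) alcohol F5. Acid‑catalysed dehydration (pyridinium p‑toluenesulfonate, toluene, 80 °C) then gives 5, so the free ortho‑hydroxy diene is never handled.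

**Further compounds**
F1 | step 9 | hepta‑O‑allyl (3S,4R,5S) endo ketone (11 with the 2‑hydroxyl of the benzoyl ring also allylated) | CC(C)=CCc1c(OCC=C)ccc(C(=O)[C@H]2[C@@H](c3c(OCC=C)ccc(C(=O)/C=C/c4ccc(OCC=C)cc4OCC=C)c3OCC=C)C=C(C)C[C@@H]2c2ccc(OCC=C)cc2)c1OCC=C
F2 | step 9 | hepta‑O‑allyl (3S,4S,5S) ketone (C4 epimer of F1, hepta‑O‑allyl ether of 14) | CC(C)=CCc1c(OCC=C)ccc(C(=O)[C@@H]2[C@@H](c3c(OCC=C)ccc(C(=O)/C=C/c4ccc(OCC=C)cc4OCC=C)c3OCC=C)C=C(C)C[C@@H]2c2ccc(OCC=C)cc2)c1OCC=C
F3 | step 7 | (3R,4S,5R) hexa‑O‑allyl endo adduct (mirror image of 11) | CC(C)=CCc1c(OCC=C)ccc(C(=O)[C@@H]2[C@H](c3c(OCC=C)ccc(C(=O)/C=C/c4ccc(OCC=C)cc4OCC=C)c3OCC=C)C=C(C)C[C@H]2c2ccc(OCC=C)cc2)c1O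
F4 | step 2 | 1‑{2,4‑dihydroxy‑3‑[(1E)‑3‑hydroxy‑3‑methylbut‑1‑en‑1‑yl]phenyl}ethanone | CC(=O)c1ccc(O)c(/C=C/C(C)(C)O)c1O
F5 | step 2 | 1‑{3‑[(1E)‑3‑hydroxy‑3‑methylbut‑1‑en‑1‑yl]‑2,4‑bis(prop‑2‑en‑1‑yloxy)phenyl}ethanone | CC(=O)c1ccc(OCC=C)c(/C=C/C(C)(C)O)c1OCC=C
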